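**Strategy.** Everything rests on cutting C1–C2, the bond joining the 14-membered carbocycle to the β-carbon of the α-methylene-γ-butyrolactone (ring O–C16–C15(=C17)–C1–C14). A C2 alkyl iodide whose other chain end carries the preformed butenolide, with a phenylsulfonylmethyl group on C15, is cyclised by radical addition–fragmentation: the C2 radical adds to C1 anti to the C14 substituent, the C15 radical expels PhSO2•, and the carbocycle, the C1 stereocentre and the exocyclic C15=C17 methylene arise in one operation. The precursor is built from nerol (C6–C13, both ring olefins), an (S)-glycerate acetonide (C2–C4), a hydroxymethyl Grignard (C18) and tulipalin A (lactone carbons), through enolate alkylation, chelate-controlled addition and an asymmetric vinylogous aldol.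

Key step: step 14

Remark (numbering and one assumption): cembrane numbering is used throughout — C1 lactone β-carbon, C2, C3 (OAc), C4 (OH, bears C18), C5, C6, C7=C8 (Z, methyl C19), C9, C10, C11=C12 (E, methyl C20), C13 (OH), C14 (lactone O), C15(=C17), C16 (C=O); (S)-BINOL is assumed to be the ligand antipode that delivers 13R,14R in step 10, otherwise (R)-BINOL is used.

**Step 1**
Reactants: 1 nerol
Product: 2 neryl bromide
Conditions: PBr3 (0.4 equiv), Et2O, −10 °C
Reagents that add atoms: phosphorus tribromide, BrP(Br)Br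
Why: SN2 bromination of the primary allylic alcohol through its phosphite ester at low temperature should leave the Z geometry (future C7=C8) untouched.

**Step 2**
Reactants: 3 methyl (4S)-2,2-dimethyl-1,3-dioxolane-4-carboxylate
Product: 5 1-[(4S)-2,2-dimethyl-1,3-dioxolan-4-yl]ethan-1-one, via Weinreb amide 4 (not isolated)
Conditions: MeNH(OMe)·HCl, i-PrMgCl, THF, −20 °C; then MeMgBr, −20 → 0 °C
Reagents that add atoms: N,O-dimethylhydroxylamine hydrochloride, CNOC.Cl (atoms in 4 only); methylmagnesium bromide, C[Mg]Br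
Why: Magnesium-amide aminolysis gives the Weinreb amide, whose chelated tetrahedral adduct with MeMgBr stops at the ketone (Weinreb ketone synthesis), and these cold non-enolising conditions should not touch the C3 stereocentre.

**Step 3**
Reactants: 5 1-[(4S)-2,2-dimethyl-1,3-dioxolan-4-yl]ethan-1-one; 2 neryl bromide
Product: 6 (4Z)-1-[(4S)-2,2-dimethyl-1,3-dioxolan-4-yl]-5,9-dimethyldeca-4,8-dien-1-one
Conditions: LDA, THF, −78 °C; then 2, DMPU, −78 → −30 °C
Reagents that add atoms: none
Why: Kinetic deprotonation should occur at the methyl group (the other α-position is a hindered alkoxy methine), and SN2 alkylation of the lithium enolate by the allylic bromide forms C5–C6 without allylic transposition.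

**Step 4**
Reactants: 6 (4Z)-1-[(4S)-2,2-dimethyl-1,3-dioxolan-4-yl]-5,9-dimethyldeca-4,8-dien-1-one
Product: 8 (2S,5Z)-2-[(4S)-2,2-dimethyl-1,3-dioxolan-4-yl]-6,10-dimethylundeca-5,9-diene-1,2-diol, via silyl carbinol 7 (not isolated)
Conditions: (i-PrO)Me2SiCH2MgCl, THF, −78 → 0 °C; then KF, KHCO3, 30% H2O2, THF/MeOH, rt
Reagents that add atoms: (isopropoxydimethylsilyl)methylmagnesium chloride, CC(C)O[Si](C)(C)C[Mg]Cl; hydrogen peroxide, OO
Why: Cram-chelate addition (Mg bridging the ketone and the dioxolane oxygen on C3, attack from the C3–H face) should set 4S, with O3 and O4 syn along C2–C3–C4–C18, and Tamao oxidation then turns the C18–Si bond into C18–OH.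

**Step 5**
Reactants: 8 (2S,5Z)-2-[(4S)-2,2-dimethyl-1,3-dioxolan-4-yl]-6,10-dimethylundeca-5,9-diene-1,2-diol
Product: 9 (2S,5Z)-2-[(4S)-2,2-dimethyl-1,3-dioxolan-4-yl]-2-hydroxy-6,10-dimethylundeca-5,9-dien-1-yl acetate
Conditions: Ac2O, pyridine, CH2Cl2, 0 °C → rt
Reagents that add atoms: acetic anhydride, CC(=O)OC(C)=O
Why: Acylation should take only the primary C18 hydroxyl, the tertiary C4 hydroxyl being inert without forcing conditions; this acetate is already the one of the target.

**Step 6**
Reactants: 9 (2S,5Z)-2-[(4S)-2,2-dimethyl-1,3-dioxolan-4-yl]-2-hydroxy-6,10-dimethylundeca-5,9-dien-1-yl acetate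
Product: 11 (2S,5Z,9E)-2-[(4S)-2,2-dimethyl-1,3-dioxolan-4-yl]-2-hydroxy-6,10-dimethyl-11-oxoundeca-5,9-dien-1-yl acetate, via allylic alcohol 10 (not isolated)
Conditions: SeO2 (0.5 equiv), t-BuOOH, salicylic acid (cat.), CH2Cl2, rt; filter; then MnO2, CH2Cl2, rt
Reagents that add atoms: selenium dioxide, O=[Se]=O; tert-butyl hydroperoxide, CC(C)(C)OO
Why: SeO2/t-BuOOH allylic oxidation (ene then [2,3] shift) should attack the more accessible terminal isopropylidene at its E-methyl, as in ω-oxidations of polyprenyl chains, and MnO2 then takes only the allylic alcohol to the (E)-enal (C13).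

**Step 7**
Reactants: 12 α-methylene-γ-butyrolactone (tulipalin A)
Product: 14 3-(bromomethyl)furan-2(5H)-one, via dibromolactone 13 (not isolated)
Conditions: Br2, CH2Cl2, 0 °C; then i-Pr2NEt, 0 °C → rt
Reagents that add atoms: bromine, BrBr
Why: Bromine addition to the exocyclic alkene followed by E2 loss of HBr towards the ring CH2 should give the conjugated endocyclic butenolide, which keeps the primary allylic bromide.

**Step 8**
Reactants: 14 3-(bromomethyl)furan-2(5H)-one
Product: 15 3-[(phenylsulfonyl)methyl]furan-2(5H)-one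
Conditions: PhSO2Na, DMF, 0 °C → rt
Reagents that add atoms: sodium benzenesulfinate, [Na+].[O-]S(=O)c1ccccc1
Why: S-alkylation of the sulfinate by the allylic bromide gives the allyl sulfone; any SN2′ isomer should be funnelled to this conjugated primary sulfone by reversible sulfinate addition–elimination.

**Step 9**
Reactants: 15 3-[(phenylsulfonyl)methyl]furan-2(5H)-one
Product: 16 trimethyl({3-[(phenylsulfonyl)methyl]furan-2-yl}oxy)silane
Conditions: TMSOTf, Et3N, Et2O, 0 °C; filtered and used crude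
Reagents that add atoms: trimethylsilyl trifluoromethanesulfonate, C[Si](C)(C)OS(=O)(=O)C(F)(F)F
Why: O-silylation and loss of a C5 proton give the aromatic 2-silyloxyfuran (silyl dienol ether formation), which is favoured over deprotonation at the sulfonylmethyl group.

**Step 10**
Reactants: 11 (2S,5Z,9E)-2-[(4S)-2,2-dimethyl-1,3-dioxolan-4-yl]-2-hydroxy-6,10-dimethyl-11-oxoundeca-5,9-dien-1-yl acetate; 16 trimethyl({3-[(phenylsulfonyl)methyl]furan-2-yl}oxy)silane
Product: 18 (2S,5Z,9E,11R)-2-[(4S)-2,2-dimethyl-1,3-dioxolan-4-yl]-2,11-dihydroxy-6,10-dimethyl-11-{(2R)-5-oxo-4-[(phenylsulfonyl)methyl]-2,5-dihydrofuran-2-yl}undeca-5,9-dien-1-yl acetate (13R,14R), via trimethylsilyl ether 17 (not isolated)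
Conditions: Ti(Oi-Pr)4/(S)-BINOL (20 mol %), Et2O, −20 °C; then 10% citric acid, MeOH, 0 °C
Reagents that add atoms: none
Why: Catalytic asymmetric vinylogous Mukaiyama aldol: the silyloxyfuran attacks through C5 to form C13–C14 as the syn (threo) adduct, the absolute sense at C13/C14 being set by the Ti–BINOL catalyst because the C3/C4 centres are too remote to interfere.

**Step 11**
Reactants: 18 the 13R,14R aldol adduct
Product: 19 C13 tert-butyldimethylsilyl ether of 18
Conditions: TBSCl, imidazole, DMAP (cat.), DMF, rt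
Reagents that add atoms: tert-butyldimethylsilyl chloride, CC(C)(C)[Si](C)(C)Cl
Why: Silylation of the secondary C13 hydroxyl under conditions that neither silylate the tertiary C4 hydroxyl nor enolise the butenolide (no silyl triflate, so C14 is safe).

**Step 12**
Reactants: 19 C13 TBS ether
Product: 20 C2,C3,C4-triol (dioxolane removed; 18-OAc and 13-OTBS retained)
Conditions: AcOH/H2O (4:1), rt
Reagents that add atoms: none
Why: Mild acid hydrolysis of the terminal isopropylidene acetal, under which the hindered secondary TBS ether, the acetate and the allyl sulfone butenolide are expected to survive.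

**Step 13**
Reactants: 20 C2,C3,C4-triol
Product: 21 C2 iodide (3-OH and 4-OH free; 3R by CIP only because iodine raises the rank of C2, same spatial arrangement)
Conditions: I2, PPh3, imidazole, CH2Cl2, 0 °C
Reagents that add atoms: iodine, II
Why: Appel-type iodination is selective for the primary C2 hydroxyl over the secondary C3 and tertiary C4 hydroxyls.

**Step 14**
Reactants: 21 C2 iodide carrying the 3-(phenylsulfonylmethyl)butenolide
Product: 22 (1R,3S,4S,7Z,11E,13R,14R)-18-acetoxy-13-(tert-butyldimethylsilyloxy)-3,4-dihydroxycembra-7,11,15(17)-trien-16,14-olide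
Conditions: (Bu3Sn)2 (2 equiv), hν (sunlamp, Pyrex), PhH, 1 mM (21 added by syringe pump), 20 °C
Reagents that add atoms: none
Why: Proposed new method: photolysis of the ditin gives Bu3Sn•, which abstracts iodine from C2; the primary C2 radical adds to C1, the β-carbon of the butenolide (14-exo-trig, C15 stays outside the new ring), and the C15 α-lactone radical expels PhSO2• by β-scission of C17–S, so the C1–C2 bond, the carbocycle and the exocyclic C15=C17 methylene form together while the ditin scavenges PhSO2• and returns Bu3Sn•. The closest known reaction types are the ditin-mediated radical allylation of alkyl iodides with 2-(sulfonylmethyl)acrylates (SH2′ addition–fragmentation) and hydride-mediated radical macrocyclisation onto enoates; addition–fragmentation onto a 3-(sulfonylmethyl)butenolide as a macrocyclisation has not been shown. The new stereocentre C1 is controlled by C14: the radical should enter anti to the C13 side chain on the neighbouring lactone carbon, as intermolecular radical additions to 5-substituted butenolides do, giving the trans (1R,14R) lactone. The step needs cyclisation to outrun 1,5-hydrogen transfer from the allylic C6–H and all bimolecular paths; the absence of any hydride donor, high dilution and photochemical initiation at room temperature are meant to secure this, and the fragmentation makes ring closure irreversible. The C3 and C4 hydroxyls are left free on purpose, because an acyloxy group on C3 could undergo a 1,2-acyloxy shift in the C2 radical.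

**Step 15**
Reactants: 22 macrocyclic 3,4-diol
Product: 23 (1R,3S,4S,7Z,11E,13R,14R)-3,18-diacetoxy-13-(tert-butyldimethylsilyloxy)-4-hydroxycembra-7,11,15(17)-trien-16,14-olide
Conditions: Ac2O, pyridine, DMAP (cat.), CH2Cl2, 0 °C → rt
Reagents that add atoms: acetic anhydride, CC(=O)OC(C)=O
Why: Acetylation of the secondary C3 hydroxyl; the tertiary C4 hydroxyl should stay free under these conditions and C13 is masked as its silyl ether.

**Step 16**
Reactants: 23 3,18-diacetate 13-TBS ether
Product: 24 target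
Conditions: HF·pyridine, pyridine/THF, 0 °C → rt
Reagents that add atoms: none
Why: Buffered fluoride desilylation should free the C13 alcohol without acetate migration or conjugate addition to the α-methylene lactone.

**Compound list**
1 | nerol, (2Z)-3,7-dimethylocta-2,6-dien-1-ol | CC(C)=CCC/C(C)=C\CO | starting material
2 | neryl bromide, (2Z)-1-bromo-3,7-dimethylocta-2,6-diene | CC(C)=CCC/C(C)=C\CBr | intermediate
3 | methyl (4S)-2,2-dimethyl-1,3-dioxolane-4-carboxylate | COC(=O)[C@@H]1COC(C)(C)O1 | starting material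
4 | (4S)-N-methoxy-N,2,2-trimethyl-1,3-dioxolane-4-carboxamide (Weinreb amide) | CON(C)C(=O)[C@@H]1COC(C)(C)O1 | intermediate (not isolated)
5 | 1-[(4S)-2,2-dimethyl-1,3-dioxolan-4-yl]ethan-1-one | CC(=O)[C@@H]1COC(C)(C)O1 | intermediate
6 | (4Z)-1-[(4S)-2,2-dimethyl-1,3-dioxolan-4-yl]-5,9-dimethyldeca-4,8-dien-1-one (C2–C12, C4 ketone) | CC(C)=CCC/C(C)=C\CCC(=O)[C@@H]1COC(C)(C)O1 | intermediate
7 | C4 tertiary alcohol of 6 with CH2SiMe2(Oi-Pr) as C18 (4R by CIP because of silicon, same spatial arrangement as 8) | C1OC(C)(C)O[C@@H]1[C@@](O)(C[Si](C)(C)OC(C)C)CC/C=C(/C)CCC=C(C)C | intermediate (not isolated)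
8 | (2S,5Z)-2-[(4S)-2,2-dimethyl-1,3-dioxolan-4-yl]-6,10-dimethylundeca-5,9-diene-1,2-diol | C1OC(C)(C)O[C@@H]1[C@@](O)(CO)CC/C=C(/C)CCC=C(C)C | intermediate
9 | (2S,5Z)-2-[(4S)-2,2-dimethyl-1,3-dioxolan-4-yl]-2-hydroxy-6,10-dimethylundeca-5,9-dien-1-yl acetate | C1OC(C)(C)O[C@@H]1[C@@](O)(COC(C)=O)CC/C=C(/C)CCC=C(C)C | intermediate
10 | (2S,5Z,9E)-2-[(4S)-2,2-dimethyl-1,3-dioxolan-4-yl]-2,11-dihydroxy-6,10-dimethylundeca-5,9-dien-1-yl acetate (C13 allylic alcohol) | C1OC(C)(C)O[C@@H]1[C@@](O)(COC(C)=O)CC/C=C(/C)CC/C=C(\C)CO | intermediate (not isolated)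
11 | (2S,5Z,9E)-2-[(4S)-2,2-dimethyl-1,3-dioxolan-4-yl]-2-hydroxy-6,10-dimethyl-11-oxoundeca-5,9-dien-1-yl acetate (C13 enal) | C1OC(C)(C)O[C@@H]1[C@@](O)(COC(C)=O)CC/C=C(/C)CC/C=C(\C)C=O | intermediate
12 | α-methylene-γ-butyrolactone (tulipalin A) | C=C1CCOC1=O | starting material
13 | 3-bromo-3-(bromomethyl)dihydrofuran-2(3H)-one | BrCC1(Br)CCOC1=O | intermediate (not isolated)
14 | 3-(bromomethyl)furan-2(5H)-one | BrCC1=CCOC1=O | intermediate
15 | 3-[(phenylsulfonyl)methyl]furan-2(5H)-one | O=C1OCC=C1CS(=O)(=O)c1ccccc1 | intermediate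
16 | trimethyl({3-[(phenylsulfonyl)methyl]furan-2-yl}oxy)silane | C[Si](C)(C)Oc1occc1CS(=O)(=O)c1ccccc1 | intermediate
17 | C13 trimethylsilyl ether of 18 | C1OC(C)(C)O[C@@H]1[C@@](O)(COC(C)=O)CC/C=C(/C)CC/C=C(\C)[C@@H](O[Si](C)(C)C)[C@@H]2OC(=O)C(CS(=O)(=O)c3ccccc3)=C2 | intermediate (not isolated)
18 | (2S,5Z,9E,11R)-2-[(4S)-2,2-dimethyl-1,3-dioxolan-4-yl]-2,11-dihydroxy-6,10-dimethyl-11-{(2R)-5-oxo-4-[(phenylsulfonyl)methyl]-2,5-dihydrofuran-2-yl}undeca-5,9-dien-1-yl acetate | C1OC(C)(C)O[C@@H]1[C@@](O)(COC(C)=O)CC/C=C(/C)CC/C=C(\C)[C@@H](O)[C@@H]2OC(=O)C(CS(=O)(=O)c3ccccc3)=C2 | intermediate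
19 | C13 tert-butyldimethylsilyl ether of 18 | C1OC(C)(C)O[C@@H]1[C@@](O)(COC(C)=O)CC/C=C(/C)CC/C=C(\C)[C@@H](O[Si](C)(C)C(C)(C)C)[C@@H]2OC(=O)C(CS(=O)(=O)c3ccccc3)=C2 | intermediate
20 | triol: 19 with the dioxolane opened (2-OH, 3-OH, 4-OH; 18-OAc; 13-OTBS) | OC[C@H](O)[C@@](O)(COC(C)=O)CC/C=C(/C)CC/C=C(\C)[C@@H](O[Si](C)(C)C(C)(C)C)[C@@H]1OC(=O)C(CS(=O)(=O)c2ccccc2)=C1 | intermediate
21 | C2 iodide of 20 | IC[C@H](O)[C@@](O)(COC(C)=O)CC/C=C(/C)CC/C=C(\C)[C@@H](O[Si](C)(C)C(C)(C)C)[C@@H]1OC(=O)C(CS(=O)(=O)c2ccccc2)=C1 | intermediate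
22 | (1R,3S,4S,7Z,11E,13R,14R)-18-acetoxy-13-(tert-butyldimethylsilyloxy)-3,4-dihydroxycembra-7,11,15(17)-trien-16,14-olide | C=C1C(=O)O[C@@H]2[C@@H]1C[C@H](O)[C@@](O)(COC(C)=O)CC/C=C(/C)CC/C=C(\C)[C@H]2O[Si](C)(C)C(C)(C)C | intermediate
23 | (1R,3S,4S,7Z,11E,13R,14R)-3,18-diacetoxy-13-(tert-butyldimethylsilyloxy)-4-hydroxycembra-7,11,15(17)-trien-16,14-olide | C=C1C(=O)O[C@@H]2[C@@H]1C[C@H](OC(C)=O)[C@@](O)(COC(C)=O)CC/C=C(/C)CC/C=C(\C)[C@H]2O[Si](C)(C)C(C)(C)C | intermediate
24 | target | C=C1C(=O)O[C@@H]2[C@@H]1C[C@H](OC(C)=O)[C@@](O)(COC(C)=O)CC/C=C(/C)CC/C=C(\C)[C@H]2O | target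

**Step count.** Total: 16 steps. Longest linear sequence: 12 steps (steps 2–6 and 10–16 from ester 3; equally steps 1, 3–6 and 10–16 from nerol).

**Steps most likely to fail**

Step 14 (the labelled step). What may go wrong: 1,5-hydrogen transfer from the allylic C6–H to the C2 radical before it adds to the β-substituted butenolide terminus; 1,3-shift of the allyl sulfone or Z→E isomerisation of C7=C8 by reversible sulfonyl-radical addition; chain failure at 1 mM. The fallback uses known chemistry: a hydride-mediated Giese-type radical macrocyclisation onto a butenolide that carries no radical leaving group, followed by base elimination. It shares the C2 radical, so it answers the sulfonyl-radical and chain problems and only eases hydrogen transfer through initiation at 0 °C. It sets out from bromide 14 and enal 11. KOAc in DMF converts 14 into 3-(acetoxymethyl)furan-2(5H)-one F1, and TMSOTf/Et3N gives 3-(acetoxymethyl)-2-(trimethylsilyloxy)furan F2. The Ti–BINOL aldol with 11 gives, through the C13 trimethylsilyl ether F3, the 13R,14R alcohol F4. TBSCl/imidazole gives the silyl ether F5, aqueous AcOH the triol F6, and I2/PPh3/imidazole the C2 iodide F7. (Me3Si)3SiH (syringe pump) with Et3B/air in benzene at 2 mM and 0 °C should close the 14-membered ring to the saturated trans-lactone F8 (mixture at C15). DBU in CH2Cl2 then eliminates acetic acid (E1cB) and the route is rejoined at macrocycle 22.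

Step 10. What may go wrong: poor facial control by the Ti–BINOL catalyst on a hindered α-branched enal with a 3-substituted silyloxyfuran; erosion of the syn:anti ratio; opening of the acetonide by the Lewis acid. The fallback replaces the aldol by a reagent-controlled allylboration and a ring-closing metathesis, and sets out from enal 11. (Z)-γ-(4-Methoxyphenoxy)allyl-diisopinocampheylborane (allyl 4-methoxyphenyl ether, s-BuLi; Ipc2BOMe; BF3·OEt2; Ipc antipode chosen for 13R,14R) should give the syn mono-aryl ether F9. TBSCl/imidazole gives the C13 silyl ether F10, and CAN in MeCN/H2O at 0 °C frees the C14 alcohol F11. 2-[(Phenylsulfonyl)methyl]acrylic acid F12 (from 2-(bromomethyl)acrylic acid and PhSO2Na) is joined through its mixed anhydride (2,4,6-trichlorobenzoyl chloride, Et3N; then F11, DMAP cat.) to give the ester F13. Grubbs second-generation catalyst in toluene at 80 °C closes the butenolide (C1=C15) and the route is rejoined at silyl ether 19.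

Step 3. What may go wrong: proton exchange between enolate and product leading to dialkylation; equilibration to the C3 enolate with β-elimination of the dioxolane oxygen or loss of configuration at C3. The fallback builds the Z olefin by carbocupration and forms C6–C7 by conjugate addition. It sets out from Weinreb amide 4 (here isolated), which with vinylmagnesium bromide gives the vinyl ketone F14. (4-Methylpent-3-en-1-yl)magnesium bromide F15 (from commercial 5-bromo-2-methylpent-2-ene and Mg) with CuBr·SMe2 adds syn across propyne to give the (Z)-alkenylcopper F16. This adds 1,4 to F14 (TMSCl, THF, −78 °C) and the route is rejoined at ketone 6, with the C7=C8 geometry fixed by the syn carbometalation.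

**Further compounds**
F1 | step 14 | 3-(acetoxymethyl)furan-2(5H)-one | CC(=O)OCC1=CCOC1=O
F2 | step 14 | 3-(acetoxymethyl)-2-(trimethylsilyloxy)furan | CC(=O)OCc1ccoc1O[Si](C)(C)C
F3 | step 14 | C13 trimethylsilyl ether of F4 | C1OC(C)(C)O[C@@H]1[C@@](O)(COC(C)=O)CC/C=C(/C)CC/C=C(\C)[C@@H](O[Si](C)(C)C)[C@@H]2OC(=O)C(COC(C)=O)=C2
F4 | step 14 | 13R,14R aldol adduct with 3-(acetoxymethyl)butenolide | C1OC(C)(C)O[C@@H]1[C@@](O)(COC(C)=O)CC/C=C(/C)CC/C=C(\C)[C@@H](O)[C@@H]2OC(=O)C(COC(C)=O)=C2
F5 | step 14 | C13 tert-butyldimethylsilyl ether of F4 | C1OC(C)(C)O[C@@H]1[C@@](O)(COC(C)=O)CC/C=C(/C)CC/C=C(\C)[C@@H](O[Si](C)(C)C(C)(C)C)[C@@H]2OC(=O)C(COC(C)=O)=C2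
F6 | step 14 | C2,C3,C4-triol from F5 | OC[C@H](O)[C@@](O)(COC(C)=O)CC/C=C(/C)CC/C=C(\C)[C@@H](O[Si](C)(C)C(C)(C)C)[C@@H]1OC(=O)C(COC(C)=O)=C1
F7 | step 14 | C2 iodide from F6 | IC[C@H](O)[C@@](O)(COC(C)=O)CC/C=C(/C)CC/C=C(\C)[C@@H](O[Si](C)(C)C(C)(C)C)[C@@H]1OC(=O)C(COC(C)=O)=C1
F8 | step 14 | saturated trans-fused macrocyclic lactone with 15-(acetoxymethyl) group, C15 epimers | CC(=O)OCC1C(=O)O[C@@H]2[C@@H]1C[C@H](O)[C@@](O)(COC(C)=O)CC/C=C(/C)CC/C=C(\C)[C@H]2O[Si](C)(C)C(C)(C)C
F9 | step 10 | syn 13-hydroxy-14-(4-methoxyphenoxy) terminal alkene | C1OC(C)(C)O[C@@H]1[C@@](O)(COC(C)=O)CC/C=C(/C)CC/C=C(\C)[C@@H](O)[C@H](Oc2ccc(OC)cc2)C=C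
F10 | step 10 | C13 tert-butyldimethylsilyl ether of F9 | C1OC(C)(C)O[C@@H]1[C@@](O)(COC(C)=O)CC/C=C(/C)CC/C=C(\C)[C@@H](O[Si](C)(C)C(C)(C)C)[C@H](Oc2ccc(OC)cc2)C=C
F11 | step 10 | C14 alcohol from F10 | C1OC(C)(C)O[C@@H]1[C@@](O)(COC(C)=O)CC/C=C(/C)CC/C=C(\C)[C@@H](O[Si](C)(C)C(C)(C)C)[C@H](O)C=C
F12 | step 10 | 2-[(phenylsulfonyl)methyl]acrylic acid | C=C(CS(=O)(=O)c1ccccc1)C(=O)O
F13 | step 10 | C14 2-[(phenylsulfonyl)methyl]acrylate of F11 | C1OC(C)(C)O[C@@H]1[C@@](O)(COC(C)=O)CC/C=C(/C)CC/C=C(\C)[C@@H](O[Si](C)(C)C(C)(C)C)[C@H](OC(=O)C(=C)CS(=O)(=O)c2ccccc2)C=C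
F14 | step 3 | 1-[(4S)-2,2-dimethyl-1,3-dioxolan-4-yl]prop-2-en-1-one | C=CC(=O)[C@@H]1COC(C)(C)O1
F15 | step 3 | (4-methylpent-3-en-1-yl)magnesium bromide | CC(C)=CCC[Mg]Br
F16 | step 3 | [(1Z)-2,6-dimethylhepta-1,5-dien-1-yl]copper | CC(C)=CCC/C(C)=C\[Cu]
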